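A direct plan would make the isoflavone first and add the C5 unit last. Phloroglucinol A1 and 2,4-dimethoxyphenylacetic acid A2 would be condensed and ring-closed to the dimethyl ether A3, A3 would be demethylated to 2'-hydroxygenistein A4, A4 would be alkylated on O7 to the prenyl ether A5, and A5 would be heated so that an aromatic Claisen shift carries the inverted allyl unit to C8. Its weakest steps would be:
- the mono-alkylation of one of four hydroxyls in A4, because the acidity gap is small and ethers at O4' and O2' and bis-ethers would compete;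
- the sigmatropic shift of A5, because the chelated 5-OH would steer the allyl group to C6 and the hot ortho-allylphenol could shift again or close a dihydrofuran;
- the ether cleavage of A3, which would add length but no complexity.

The route proposed here instead takes ring A apart. C8a and C8, with the quaternary carbon already attached, come from 3,3-dimethylpent-4-enoyl chloride as a ketene; C7/C6 and C5/C4a come from two molecules of a silyl ynol ether. One thermal cascade (two [2+2] cycloadditions, two four-electron ring openings, one six-electron electrocyclisation) should deliver phenol 13 with the C8 substituent in place, O5 and O7 silylated and only the future O1 free. Ring C is then closed onto this single hydroxyl. Hence no hydroxyl has to be singled out by alkylation, no sigmatropic shift has to choose between C6 and C8, and no alkyl ether has to be cleaved.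

Key step: step 3

Remark: the target is achiral, so no stereocentre has to be set; positions are numbered as in the target chromone (ring A: C4a to C8a), and all phenols are carried as triisopropylsilyl ethers so that the aryl-bound 1,1-dimethylallyl group never meets a strong acid.

Step 1
Reactants: 1 acetylene (ethyne)
Product: 4 (triisopropylsilyloxy)ethyne, via lithium acetylide 2 (not isolated), via lithium ethynolate 3 (not isolated)
Conditions: n-BuLi, THF, −78 °C; LiOOt-Bu (from t-BuOOH and LiN(SiMe3)2), −78 → −20 °C; then i-Pr3SiOTf, −78 → 0 °C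
Reagents that add atoms: tert-butyl hydroperoxide, CC(C)(C)OO; triisopropylsilyl trifluoromethanesulfonate, CC(C)[Si](OS(=O)(=O)C(F)(F)F)(C(C)C)C(C)C
Why: The acetylide attacks the peroxide oxygen of LiOOt-Bu (electrophilic oxygen transfer to a lithium acetylide) to give ynolate 3, which the hard, bulky silyl triflate should capture on oxygen (silyl ynol ether synthesis by ynolate O-silylation); no stereocentre is formed.

Step 2
Reactants: 5 3,3-dimethylpent-4-enoic acid
Product: 6 3,3-dimethylpent-4-enoyl chloride
Conditions: (COCl)2, DMF (cat.), CH2Cl2, 0 °C → rt; distillation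
Reagents that add atoms: oxalyl chloride, O=C(Cl)C(=O)Cl
Why: Acid chloride formation through the chloroiminium (Vilsmeier-type) catalyst; the isolated monosubstituted alkene should not add HCl under these conditions.

Step 3
Reactants: 6 3,3-dimethylpent-4-enoyl chloride; 4 (triisopropylsilyloxy)ethyne (2 molecules)
Product: 13 2-(2-methylbut-3-en-2-yl)-3,5-bis(triisopropylsilyloxy)phenol, via ketene 7 (not isolated), via siloxycyclobutenone 8 (not isolated), via vinylketene 9 (not isolated), via alkenylcyclobutenone 10 (not isolated), via dienylketene 11 (not isolated), via cyclohexadienone 12 (not isolated)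
Conditions: 6 added slowly to 4 (2.4 equiv) and Et3N (1.5 equiv), toluene, 0 → 25 °C; filtration under Ar; then 90 °C
Reagents that add atoms: none
Why: Et3N dehydrochlorinates 6 to ketene 7 (as hindered as tert-butylketene, hence slow to dimerise), whose carbonyl carbon is attacked by the nucleophilic CH terminus of ynol ether 4 in a [2+2] cycloaddition to give 8; on heating, 8 opens (four-electron, conrotatory) to vinylketene 9, which takes up the second molecule of 4 with the same polarity to give 10, and 10 opens to dienylketene 11, which closes to dienone 12 and tautomerises to 13. The closest known reaction type is the Danheiser benzannulation of cyclobutenones with silyloxyalkynes, fed here by the known [2+2] cycloaddition of a ketene with a silyl ynol ether. Ring A is closed by a thermal six-electron disrotatory electrocyclisation that joins C8a to C8, after the first cycloaddition has made the C7–C8 bond and the second the C5–C6 and C4a–C8a bonds. No stereocentre remains: the sp3 centres of 8, 10 and 12 are racemic and vanish on aromatisation. The step needs three selectivities: the regiochemistry of both cycloadditions, fixed by the polarity of ketene and ynol ether; outward rotation of the tert-alkyl group when 8 opens, secured by its bulk, so that hydrogen points inward in the ring closure; and enolisation of 12 faster than a [3,3] shift of its 1,1-dimethylallyl group to oxygen or to the para carbon, for which the remaining Et3N serves as proton shuttle. Because the only free hydroxyl of 13 stems from the ketene carbonyl, it sits beside the quaternary substituent and later becomes O1.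

Step 4
Reactants: 14 2,4-dihydroxyphenylacetic acid
Product: 16 2-[2,4-bis(triisopropylsilyloxy)phenyl]acetic acid, via silyl ester 15 (not isolated)
Conditions: i-Pr3SiCl (3.3 equiv), imidazole, DMF, rt; then AcOH/THF/H2O, rt
Reagents that add atoms: triisopropylsilyl chloride, CC(C)[Si](Cl)(C(C)C)C(C)C
Why: Imidazole-mediated silylation of both phenols and the acid, then selective hydrolysis of the far more labile silyl ester; the bulky silyl ethers are chosen so that the ortho oxygen should not lactonise onto the later acid chloride.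

Step 5
Reactants: 16 2-[2,4-bis(triisopropylsilyloxy)phenyl]acetic acid
Product: 17 2-[2,4-bis(triisopropylsilyloxy)phenyl]acetyl chloride
Conditions: (COCl)2, DMF (cat.), CH2Cl2, 0 °C; used crude
Reagents that add atoms: oxalyl chloride, O=C(Cl)C(=O)Cl
Why: Acid chloride formation through the chloroiminium catalyst at low temperature, which aryl triisopropylsilyl ethers should tolerate.

Step 6
Reactants: 13 2-(2-methylbut-3-en-2-yl)-3,5-bis(triisopropylsilyloxy)phenol; 17 2-[2,4-bis(triisopropylsilyloxy)phenyl]acetyl chloride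
Product: 19 2-[2,4-bis(triisopropylsilyloxy)phenyl]-1-[2-hydroxy-3-(2-methylbut-3-en-2-yl)-4,6-bis(triisopropylsilyloxy)phenyl]ethan-1-one, via bromomagnesium phenolate 18 (not isolated)
Conditions: EtMgBr (1.0 equiv), Et2O, 0 °C; solvent change to toluene; 17 (1.1 equiv), 25 → 60 °C; aq NH4Cl
Reagents that add atoms: none
Why: Metal-template (ortho-coordinated) Friedel–Crafts C-acylation of a bromomagnesium phenolate: magnesium holds the acid chloride next to the only free ortho carbon (the other ortho position carries the quaternary group, and the remaining CH lies between two silyloxy groups and is not ortho to O–Mg), and the HCl formed is taken up by the phenolate so that no acid reaches the alkene.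

Step 7
Reactants: 19 2-[2,4-bis(triisopropylsilyloxy)phenyl]-1-[2-hydroxy-3-(2-methylbut-3-en-2-yl)-4,6-bis(triisopropylsilyloxy)phenyl]ethan-1-one
Product: 21 3-[2,4-bis(triisopropylsilyloxy)phenyl]-8-(2-methylbut-3-en-2-yl)-5,7-bis(triisopropylsilyloxy)-4H-chromen-4-one, via enaminone 20 (not isolated)
Conditions: Me2NCH(OMe)2 (3 equiv), toluene, 80 °C
Reagents that add atoms: N,N-dimethylformamide dimethyl acetal, COC(OC)N(C)C
Why: Deoxybenzoin route to isoflavones: the active methylene condenses with the amide acetal to enaminone 20, and the single free phenol adds to the β-carbon and expels dimethylamine (oxa-Michael addition–elimination closing the six-membered ring C), so the pyranone can close only toward the carbon that bears the tert-alkyl group.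

Step 8
Reactants: 21 3-[2,4-bis(triisopropylsilyloxy)phenyl]-8-(2-methylbut-3-en-2-yl)-5,7-bis(triisopropylsilyloxy)-4H-chromen-4-one
Product: 22 3-(2,4-dihydroxyphenyl)-5,7-dihydroxy-8-(2-methylbut-3-en-2-yl)-4H-chromen-4-one
Conditions: n-Bu4NF (4.5 equiv), AcOH (4.5 equiv), THF, 0 °C → rt
Reagents that add atoms: none
Why: Fluoride cleavage of the four aryl silyl ethers (Si–F bond formation), buffered with acetic acid so that neither the 1,1-dimethylallyl alkene nor the base-sensitive C2 of the isoflavone should be touched.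

**Compound list**
1 | acetylene (ethyne) | C#C | starting material
2 | lithium acetylide | [Li]C#C | intermediate
3 | lithium ethynolate | [Li]OC#C | intermediate
4 | (triisopropylsilyloxy)ethyne | C#CO[Si](C(C)C)(C(C)C)C(C)C | intermediate
5 | 3,3-dimethylpent-4-enoic acid | C=CC(C)(C)CC(=O)O | starting material
6 | 3,3-dimethylpent-4-enoyl chloride | C=CC(C)(C)CC(=O)Cl | intermediate
7 | 3,3-dimethylpenta-1,4-dien-1-one [(2-methylbut-3-en-2-yl)ketene] | C=CC(C)(C)C=C=O | intermediate
8 | rac-4-(2-methylbut-3-en-2-yl)-3-(triisopropylsilyloxy)cyclobut-2-en-1-one | O=C1C=C(O[Si](C(C)C)(C(C)C)C(C)C)C1C(C)(C)C=C | intermediate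
9 | (3Z)-5,5-dimethyl-3-(triisopropylsilyloxy)hepta-1,3,6-trien-1-one | O=C=C/C(O[Si](C(C)C)(C(C)C)C(C)C)=C/C(C)(C)C=C | intermediate
10 | rac-4-[(1Z)-3,3-dimethyl-1-(triisopropylsilyloxy)penta-1,4-dien-1-yl]-3-(triisopropylsilyloxy)cyclobut-2-en-1-one | O=C1C=C(O[Si](C(C)C)(C(C)C)C(C)C)C1/C(O[Si](C(C)C)(C(C)C)C(C)C)=C/C(C)(C)C=C | intermediate
11 | (3E,5Z)-7,7-dimethyl-3,5-bis(triisopropylsilyloxy)nona-1,3,5,8-tetraen-1-one | O=C=C/C(O[Si](C(C)C)(C(C)C)C(C)C)=C\C(O[Si](C(C)C)(C(C)C)C(C)C)=C\C(C)(C)C=C | intermediate
12 | rac-6-(2-methylbut-3-en-2-yl)-3,5-bis(triisopropylsilyloxy)cyclohexa-2,4-dien-1-one | O=C1C=C(O[Si](C(C)C)(C(C)C)C(C)C)C=C(O[Si](C(C)C)(C(C)C)C(C)C)C1C(C)(C)C=C | intermediate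
13 | 2-(2-methylbut-3-en-2-yl)-3,5-bis(triisopropylsilyloxy)phenol | Oc1cc(O[Si](C(C)C)(C(C)C)C(C)C)cc(O[Si](C(C)C)(C(C)C)C(C)C)c1C(C)(C)C=C | intermediate
14 | 2,4-dihydroxyphenylacetic acid | OC(=O)Cc1ccc(O)cc1O | starting material
15 | triisopropylsilyl 2-[2,4-bis(triisopropylsilyloxy)phenyl]acetate | O=C(Cc1ccc(O[Si](C(C)C)(C(C)C)C(C)C)cc1O[Si](C(C)C)(C(C)C)C(C)C)O[Si](C(C)C)(C(C)C)C(C)C | intermediate
16 | 2-[2,4-bis(triisopropylsilyloxy)phenyl]acetic acid | OC(=O)Cc1ccc(O[Si](C(C)C)(C(C)C)C(C)C)cc1O[Si](C(C)C)(C(C)C)C(C)C | intermediate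
17 | 2-[2,4-bis(triisopropylsilyloxy)phenyl]acetyl chloride | ClC(=O)Cc1ccc(O[Si](C(C)C)(C(C)C)C(C)C)cc1O[Si](C(C)C)(C(C)C)C(C)C | intermediate
18 | bromomagnesium 2-(2-methylbut-3-en-2-yl)-3,5-bis(triisopropylsilyloxy)phenolate | Br[Mg]Oc1cc(O[Si](C(C)C)(C(C)C)C(C)C)cc(O[Si](C(C)C)(C(C)C)C(C)C)c1C(C)(C)C=C | intermediate
19 | 2-[2,4-bis(triisopropylsilyloxy)phenyl]-1-[2-hydroxy-3-(2-methylbut-3-en-2-yl)-4,6-bis(triisopropylsilyloxy)phenyl]ethan-1-one | C=CC(C)(C)c1c(O)c(C(=O)Cc2ccc(O[Si](C(C)C)(C(C)C)C(C)C)cc2O[Si](C(C)C)(C(C)C)C(C)C)c(O[Si](C(C)C)(C(C)C)C(C)C)cc1O[Si](C(C)C)(C(C)C)C(C)C | intermediate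
20 | 2-[2,4-bis(triisopropylsilyloxy)phenyl]-3-(dimethylamino)-1-[2-hydroxy-3-(2-methylbut-3-en-2-yl)-4,6-bis(triisopropylsilyloxy)phenyl]prop-2-en-1-one | C=CC(C)(C)c1c(O)c(C(=O)C(=CN(C)C)c2ccc(O[Si](C(C)C)(C(C)C)C(C)C)cc2O[Si](C(C)C)(C(C)C)C(C)C)c(O[Si](C(C)C)(C(C)C)C(C)C)cc1O[Si](C(C)C)(C(C)C)C(C)C | intermediate
21 | 3-[2,4-bis(triisopropylsilyloxy)phenyl]-8-(2-methylbut-3-en-2-yl)-5,7-bis(triisopropylsilyloxy)-4H-chromen-4-one | C=CC(C)(C)c1c(O[Si](C(C)C)(C(C)C)C(C)C)cc(O[Si](C(C)C)(C(C)C)C(C)C)c2c(=O)c(-c3ccc(O[Si](C(C)C)(C(C)C)C(C)C)cc3O[Si](C(C)C)(C(C)C)C(C)C)coc12 | intermediate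
22 | 3-(2,4-dihydroxyphenyl)-5,7-dihydroxy-8-(2-methylbut-3-en-2-yl)-4H-chromen-4-one (achiral) | C=CC(C)(C)c1c(O)cc(O)c2c(=O)c(-c3ccc(O)cc3O)coc12 | target

Total step count: 8. Longest linear sequence: 5 steps (2, 3, 6, 7, 8; equally long from 1 or from 14).

**Steps most likely to fail**

Step 3 (key step). The ketene may dimerise, or 6 may acylate the ynol ether, before the first cycloaddition. Vinylketene 9 may be captured too slowly. Dienone 12 may be diverted by a sigmatropic shift of its allyl group before it enolises. The product phenol may be acylated by ketenes. The fallback replaces steps 1 to 3; it sets out from commercial phloroglucinol, not from a numbered compound, and comes back to the route at 13. Phloroglucinol would be silylated twice (i-Pr3SiCl, imidazole, DMF) to 3,5-bis(triisopropylsilyloxy)phenol F1. F1 would be O-alkylated with prenyl bromide (K2CO3, acetone) to 1-[(3-methylbut-2-en-1-yl)oxy]-3,5-bis(triisopropylsilyloxy)benzene F2. F2 would be heated in N,N-diethylaniline (about 180 °C). Its two ortho positions are equivalent and the para carbon lies between two silyloxy groups, so the ortho Claisen rearrangement should give 13.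

Step 6. Acylation may occur on oxygen instead of carbon, or not at all at the crowded ring carbon. The fallback sets out from 13 and comes back at 19. Phenol 13 would be ortho-formylated (MgCl2, Et3N, paraformaldehyde, MeCN, reflux) to 2-hydroxy-3-(2-methylbut-3-en-2-yl)-4,6-bis(triisopropylsilyloxy)benzaldehyde F3. Commercial 2,4-dihydroxybenzaldehyde would be silylated (i-Pr3SiOTf, 2,6-lutidine) to 2,4-bis(triisopropylsilyloxy)benzaldehyde F4 and condensed with tosylhydrazide to the N-tosylhydrazone of 2,4-bis(triisopropylsilyloxy)benzaldehyde F5. F3 and F5 would be heated with Cs2CO3 in dioxane; the aryldiazomethane formed in situ should insert into the formyl C–H bond (addition, loss of N2, 1,2-hydride shift) to give 19.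

Step 1. The ynolate may be silylated on carbon (giving a silylketene) instead of oxygen, and lithium acetylide may disproportionate on warming. The fallback sets out from commercial bromoacetaldehyde diethyl acetal, not from a numbered compound, and comes back at 4. The acetal would be hydrolysed (aqueous acid) to bromoacetaldehyde F6. F6 would be converted with i-Pr3SiOTf and Et3N into (Z)-(2-bromoethenyloxy)triisopropylsilane F7. F7 would be dehydrobrominated with LiN(i-Pr)2 (2 equiv, THF, −78 °C) and protonated to give 4. This is the dehydrohalogenation of a β-halovinyl ether, the classical entry to 1-alkynyl ethers, and the silyl group sits on oxygen from the start.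

**Further compounds**
F1 | step 3 | 3,5-bis(triisopropylsilyloxy)phenol | Oc1cc(O[Si](C(C)C)(C(C)C)C(C)C)cc(O[Si](C(C)C)(C(C)C)C(C)C)c1
F2 | step 3 | 1-[(3-methylbut-2-en-1-yl)oxy]-3,5-bis(triisopropylsilyloxy)benzene | CC(C)=CCOc1cc(O[Si](C(C)C)(C(C)C)C(C)C)cc(O[Si](C(C)C)(C(C)C)C(C)C)c1
F3 | step 6 | 2-hydroxy-3-(2-methylbut-3-en-2-yl)-4,6-bis(triisopropylsilyloxy)benzaldehyde | C=CC(C)(C)c1c(O)c(C=O)c(O[Si](C(C)C)(C(C)C)C(C)C)cc1O[Si](C(C)C)(C(C)C)C(C)C
F4 | step 6 | 2,4-bis(triisopropylsilyloxy)benzaldehyde | O=Cc1ccc(O[Si](C(C)C)(C(C)C)C(C)C)cc1O[Si](C(C)C)(C(C)C)C(C)C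
F5 | step 6 | N'-[(E)-[2,4-bis(triisopropylsilyloxy)phenyl]methylidene]-4-methylbenzenesulfonohydrazide | Cc1ccc(cc1)S(=O)(=O)N/N=C/c1ccc(O[Si](C(C)C)(C(C)C)C(C)C)cc1O[Si](C(C)C)(C(C)C)C(C)C
F6 | step 1 | bromoacetaldehyde | BrCC=O
F7 | step 1 | (Z)-(2-bromoethenyloxy)triisopropylsilane | Br/C=C\O[Si](C(C)C)(C(C)C)C(C)C
A1 | direct plan | phloroglucinol (benzene-1,3,5-triol) | Oc1cc(O)cc(O)c1
A2 | direct plan | 2,4-dimethoxyphenylacetic acid | COc1ccc(CC(=O)O)c(OC)c1
A3 | direct plan | 3-(2,4-dimethoxyphenyl)-5,7-dihydroxy-4H-chromen-4-one | COc1ccc(-c2coc3cc(O)cc(O)c3c2=O)c(OC)c1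
A4 | direct plan | 3-(2,4-dihydroxyphenyl)-5,7-dihydroxy-4H-chromen-4-one (2'-hydroxygenistein) | O=c1c(-c2ccc(O)cc2O)coc2cc(O)cc(O)c12
A5 | direct plan | 3-(2,4-dihydroxyphenyl)-5-hydroxy-7-[(3-methylbut-2-en-1-yl)oxy]-4H-chromen-4-one | CC(C)=CCOc1cc(O)c2c(=O)c(-c3ccc(O)cc3O)coc2c1
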